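**Strategy.** The route rests on disconnecting the C4–C4a bond of the O-methylated flavone unit. In its ring A, C8 holds the diaryl ether oxygen, so C4a is the only open carbon next to the O1-bearing C8a and is activated by the C5 (ortho) and C7 (para) oxygens. A β-aryloxycinnamic acid, the Z enol ether of 2-(4-bromophenoxy)-3,5-dimethoxyphenol and 4-methoxyphenylpropiolic acid, is therefore cyclised by tethered Friedel–Crafts acylation; one operation closes pyranone ring C and fixes the 5,7,8-oxygenation pattern. The aryl bromide then serves to attach the apigenin unit by borylation and oxidative arylation of a protected 5,7-dihydroxychromone, before a single boron trichloride deprotection.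

Key step: step 7

Remarks on the chemistry:
- The target has no stereocentre, axis or configured double bond, so it is one achiral compound and no enantiocontrol is needed. The only configured element in the route is the Z enol ether of 9–11.
- A free catechol is avoided on the way to the precursor. Catechols add twice to alkynoates (giving 1,3-benzodioxoles) and are oxidised under copper(II)/air. The two oxygens are therefore differentiated from the start: the existing phenol is masked as a MOM ether before the aldehyde carbon is exchanged for oxygen.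
- 5,7-Dihydroxychromone is taken as a purchasable building block.

Step 1
Reactants: 1 2-hydroxy-4,6-dimethoxybenzaldehyde
Product: 2 4,6-dimethoxy-2-(methoxymethoxy)benzaldehyde
Conditions: NaH, DMF, 0 °C; MOMCl, 0 °C → rt
Reagents that add atoms: chloromethyl methyl ether, COCCl
Why: Williamson-type O-alkylation of the sodium phenoxide, which breaks the chelate to the aldehyde, masks the oxygen that will later carry the enol ether with a group stable to peracid, base and copper(II).

Step 2
Reactants: 2 4,6-dimethoxy-2-(methoxymethoxy)benzaldehyde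
Product: 4 2,4-dimethoxy-6-(methoxymethoxy)phenol, via aryl formate 3 (not isolated)
Conditions: mCPBA, NaHCO3, CH2Cl2, 0 °C → rt; aq. Na2S2O3 wash; then K2CO3, MeOH, rt
Reagents that add atoms: 3-chloroperoxybenzoic acid, OOC(=O)c1cccc(Cl)c1
Why: Baeyer–Villiger (Dakin-type) oxidation, in which the trioxygenated aryl group migrates in preference to hydride, gives the formate, and methanolysis after removal of excess peracid should release the central phenol without over-oxidation.

Step 3
Reactants: 4 2,4-dimethoxy-6-(methoxymethoxy)phenol; 5 4-bromophenylboronic acid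
Product: 6 2-(4-bromophenoxy)-1,5-dimethoxy-3-(methoxymethoxy)benzene
Conditions: Cu(OAc)2, pyridine, 4 Å MS, CH2Cl2, air, rt (excess 5)
Reagents that add atoms: none
Why: Chan–Lam oxidative O-arylation couples electron-rich, ortho-substituted phenols with arylboronic acids at room temperature and leaves the aryl bromide untouched, so the central oxygen is arylated while its neighbour is still masked.

Step 4
Reactants: 6 2-(4-bromophenoxy)-1,5-dimethoxy-3-(methoxymethoxy)benzene
Product: 7 2-(4-bromophenoxy)-3,5-dimethoxyphenol
Conditions: conc. HCl (cat.), MeOH, 50 °C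
Reagents that add atoms: none
Why: Acid-catalysed acetal exchange with methanol removes the MOM group as dimethoxymethane under conditions to which aryl methyl ethers, the diaryl ether and the aryl bromide are inert.

Step 5
Reactants: 7 2-(4-bromophenoxy)-3,5-dimethoxyphenol; 8 ethyl 3-(4-methoxyphenyl)propiolate
Product: 9 ethyl (2Z)-3-[2-(4-bromophenoxy)-3,5-dimethoxyphenoxy]-3-(4-methoxyphenyl)prop-2-enoate
Conditions: K2CO3, DMF, 90 °C
Reagents that add atoms: none
Why: Base-mediated oxa-Michael addition of the phenoxide to the aryl-bearing carbon of the alkynoate (first stage of the Ruhemann sequence) proceeds by anti addition, which places the ester cis to the aryloxy group (Z), also the less congested isomer because the ester is trans to the anisyl ring.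

Step 6
Reactants: 9 ethyl (2Z)-3-[2-(4-bromophenoxy)-3,5-dimethoxyphenoxy]-3-(4-methoxyphenyl)prop-2-enoate
Product: 10 (2Z)-3-[2-(4-bromophenoxy)-3,5-dimethoxyphenoxy]-3-(4-methoxyphenyl)prop-2-enoic acid
Conditions: LiOH·H2O, THF/MeOH/H2O, rt → 40 °C; then 1 M HCl, 0 °C, to pH 3
Reagents that add atoms: lithium hydroxide, [Li+].[OH-]
Why: Mild saponification by acyl–oxygen cleavage frees the acid, while low temperature and cold acidification avoid displacement of the phenoxide, enol ether hydrolysis and decarboxylation.

Step 7
Reactants: 10 (2Z)-3-[2-(4-bromophenoxy)-3,5-dimethoxyphenoxy]-3-(4-methoxyphenyl)prop-2-enoic acid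
Product: 12 8-(4-bromophenoxy)-5,7-dimethoxy-2-(4-methoxyphenyl)-4H-chromen-4-one, via mixed methanesulfonic anhydride 11 (not isolated)
Conditions: Eaton's reagent (7.7 wt% P2O5 in MeSO3H), rt → 45 °C; pour onto ice
Reagents that add atoms: none
Why: Methanesulfonic anhydride present in the medium turns acid 10 into mixed anhydride 11, which ionises to an acylium ion that is captured by the carbon of the trioxygenated ring ortho to the enol ether oxygen, and loss of a proton restores aromaticity to give the chromone (intramolecular Friedel–Crafts acylation). The closest known reaction type is the Ruhemann flavone synthesis, the cycloacylation of β-aryloxycinnamic acids in a strong dehydrating acid. Pyranone ring C closes by 6-exo attack of the arene on the acyl carbon, with the carbonyl oxygen left outside the new ring and the Z double bond holding acyl group and arene on the same side. No stereocentre is formed. The step needs regioselectivity, which the substrate secures: the attacked carbon (future C4a) is the only unsubstituted position ortho to the tethering oxygen because the other ortho carbon (future C8) carries the 4-bromophenoxy group, and it is activated by an ortho and a para methoxy group, whereas the bromophenyl ring is out of reach and the anisyl ring could only be attacked meta to its methoxy group in a five-membered closure. The step also needs the acid cis to the aryloxy oxygen, which the Z geometry from step 5 provides and which reversible C-protonation of the enol ether in the acid keeps supplying, so that ring closure is the only outlet.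

Step 8
Reactants: 12 8-(4-bromophenoxy)-5,7-dimethoxy-2-(4-methoxyphenyl)-4H-chromen-4-one
Product: 13 5,7-dimethoxy-2-(4-methoxyphenyl)-8-[4-(4,4,5,5-tetramethyl-1,3,2-dioxaborolan-2-yl)phenoxy]-4H-chromen-4-one
Conditions: B2pin2, PdCl2(dppf), KOAc, 1,4-dioxane, 90 °C
Reagents that add atoms: bis(pinacolato)diboron, CC1(C)OB(OC1(C)C)B1OC(C)(C)C(C)(C)O1
Why: Miyaura borylation of an aryl bromide with the weak base KOAc tolerates the chromone, the aryl ethers and the diaryl ether.

Step 9
Reactants: 14 5,7-dihydroxy-4H-chromen-4-one
Product: 15 5,7-bis(benzyloxy)-4H-chromen-4-one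
Conditions: BnBr (excess), K2CO3, n-Bu4NI (cat.), DMF, 70 °C
Reagents that add atoms: benzyl bromide, BrCc1ccccc1
Why: Williamson etherification under forcing carbonate conditions should benzylate both the free 7-OH and the chelated 5-OH, giving a chromone without acidic protons for the palladium step.

Step 10
Reactants: 13 5,7-dimethoxy-2-(4-methoxyphenyl)-8-[4-(4,4,5,5-tetramethyl-1,3,2-dioxaborolan-2-yl)phenoxy]-4H-chromen-4-one; 15 5,7-bis(benzyloxy)-4H-chromen-4-one
Product: 16 8-{4-[5,7-bis(benzyloxy)-4-oxo-4H-chromen-2-yl]phenoxy}-5,7-dimethoxy-2-(4-methoxyphenyl)-4H-chromen-4-one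
Conditions: Pd(TFA)2 (cat.), 5-nitro-1,10-phenanthroline (cat.), O2 (1 atm), DMSO, 80 °C (15 in excess)
Reagents that add atoms: none
Why: Oxidative boron-Heck arylation of a chromone: aryl transfer from boron to Pd(II), carbopalladation of C2=C3 with the aryl group delivered to C2, epimerisation through the palladium enolate and β-hydride elimination should give the flavone, with O2 reoxidising Pd(0).

Step 11
Reactants: 16 8-{4-[5,7-bis(benzyloxy)-4-oxo-4H-chromen-2-yl]phenoxy}-5,7-dimethoxy-2-(4-methoxyphenyl)-4H-chromen-4-one
Product: 17 8-[4-(5,7-dihydroxy-4-oxo-4H-chromen-2-yl)phenoxy]-5-hydroxy-7-methoxy-2-(4-methoxyphenyl)-4H-chromen-4-one (target)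
Conditions: BCl3 (excess), pentamethylbenzene, CH2Cl2, −78 °C → rt; MeOH, then aq. NaHCO3 work-up
Reagents that add atoms: none
Why: Lewis-acid ether cleavage with BCl3 removes both benzyl ethers (benzyl cations trapped by pentamethylbenzene) and, through chelation to the C4 carbonyl, the peri 5-methyl ether, while the non-chelated 7- and 4'-methyl ethers and the diaryl ether should be left intact.

**Compound list**

1 | 2-hydroxy-4,6-dimethoxybenzaldehyde | COc1cc(O)c(C=O)c(OC)c1 | starting material
2 | 4,6-dimethoxy-2-(methoxymethoxy)benzaldehyde | COCOc1cc(OC)cc(OC)c1C=O | intermediate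
3 | 2,4-dimethoxy-6-(methoxymethoxy)phenyl formate | COCOc1cc(OC)cc(OC)c1OC=O | intermediate (not isolated)
4 | 2,4-dimethoxy-6-(methoxymethoxy)phenol | COCOc1cc(OC)cc(OC)c1O | intermediate
5 | 4-bromophenylboronic acid | OB(O)c1ccc(Br)cc1 | starting material
6 | 2-(4-bromophenoxy)-1,5-dimethoxy-3-(methoxymethoxy)benzene | COCOc1cc(OC)cc(OC)c1Oc1ccc(Br)cc1 | intermediate
7 | 2-(4-bromophenoxy)-3,5-dimethoxyphenol | Oc1cc(OC)cc(OC)c1Oc1ccc(Br)cc1 | intermediate
8 | ethyl 3-(4-methoxyphenyl)propiolate | CCOC(=O)C#Cc1ccc(OC)cc1 | starting material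
9 | ethyl (2Z)-3-[2-(4-bromophenoxy)-3,5-dimethoxyphenoxy]-3-(4-methoxyphenyl)prop-2-enoate | CCOC(=O)/C=C(\Oc1cc(OC)cc(OC)c1Oc1ccc(Br)cc1)c1ccc(OC)cc1 | intermediate
10 | (2Z)-3-[2-(4-bromophenoxy)-3,5-dimethoxyphenoxy]-3-(4-methoxyphenyl)prop-2-enoic acid | OC(=O)/C=C(\Oc1cc(OC)cc(OC)c1Oc1ccc(Br)cc1)c1ccc(OC)cc1 | intermediate (key-step precursor)
11 | (2Z)-3-[2-(4-bromophenoxy)-3,5-dimethoxyphenoxy]-3-(4-methoxyphenyl)prop-2-enoic methanesulfonic anhydride | CS(=O)(=O)OC(=O)/C=C(\Oc1cc(OC)cc(OC)c1Oc1ccc(Br)cc1)c1ccc(OC)cc1 | intermediate (not isolated)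
12 | 8-(4-bromophenoxy)-5,7-dimethoxy-2-(4-methoxyphenyl)-4H-chromen-4-one | COc1ccc(-c2cc(=O)c3c(OC)cc(OC)c(Oc4ccc(Br)cc4)c3o2)cc1 | intermediate (key-step product)
13 | 5,7-dimethoxy-2-(4-methoxyphenyl)-8-[4-(4,4,5,5-tetramethyl-1,3,2-dioxaborolan-2-yl)phenoxy]-4H-chromen-4-one | COc1ccc(-c2cc(=O)c3c(OC)cc(OC)c(Oc4ccc(B5OC(C)(C)C(C)(C)O5)cc4)c3o2)cc1 | intermediate
14 | 5,7-dihydroxy-4H-chromen-4-one | O=c1ccoc2cc(O)cc(O)c12 | starting material
15 | 5,7-bis(benzyloxy)-4H-chromen-4-one | O=c1ccoc2cc(OCc3ccccc3)cc(OCc3ccccc3)c12 | intermediate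
16 | 8-{4-[5,7-bis(benzyloxy)-4-oxo-4H-chromen-2-yl]phenoxy}-5,7-dimethoxy-2-(4-methoxyphenyl)-4H-chromen-4-one | COc1ccc(-c2cc(=O)c3c(OC)cc(OC)c(Oc4ccc(-c5cc(=O)c6c(OCc7ccccc7)cc(OCc8ccccc8)cc6o5)cc4)c3o2)cc1 | intermediate
17 | 8-[4-(5,7-dihydroxy-4-oxo-4H-chromen-2-yl)phenoxy]-5-hydroxy-7-methoxy-2-(4-methoxyphenyl)-4H-chromen-4-one | COc1ccc(-c2cc(=O)c3c(O)cc(OC)c(Oc4ccc(-c5cc(=O)c6c(O)cc(O)cc6o5)cc4)c3o2)cc1 | target

**Step count.** Total: 11 steps. Longest linear sequence: 10 steps (steps 1–8, 10, 11); step 9 is a one-step side branch.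

**Steps most likely to fail, with fallbacks**

Step 10 is the least secure. Protodeboronation, oxidation or homocoupling of the boronate may outrun insertion into the electron-rich chromone, or β-hydride elimination may be incomplete and leave material at the flavanone oxidation level. The fallback sets out from 13 and 15 and comes back at 16, forming the bond and adjusting the oxidation level in separate operations. Boronate 13 would be cleaved (NaIO4, NH4OAc, aqueous acetone) to {4-[5,7-dimethoxy-2-(4-methoxyphenyl)-4-oxo-4H-chromen-8-yl]oxyphenyl}boronic acid F1. F1 would add to 15 in a cationic Pd(II)-catalysed conjugate addition (Pd(TFA)2, 2,2'-bipyridine, NH4PF6, water, 1,2-dichloroethane, 60 °C) to give racemic 8-{4-[(2RS)-5,7-bis(benzyloxy)-4-oxo-3,4-dihydro-2H-chromen-2-yl]phenoxy}-5,7-dimethoxy-2-(4-methoxyphenyl)-4H-chromen-4-one F2. Dehydrogenation of this flavanone with catalytic iodine in DMSO at 120 °C would give 16; the stereocentre of F2 is erased in that step.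

Step 7 carries the strategy. Cleavage of the enol ether by adventitious water, decarboxylation of the acid, or sulfonation or demethylation of the very electron-rich ring may compete with ring closure. The fallback sets out from phenol 7 and comes back at 12, building ring C by the classical chalcone route instead. Ortho C-acetylation of 7 under boron chelate control (Ac2O, BF3·OEt2, 80 °C, Fries-type) would give 1-[3-(4-bromophenoxy)-2-hydroxy-4,6-dimethoxyphenyl]ethan-1-one F3. Claisen–Schmidt condensation with 4-methoxybenzaldehyde (KOH, EtOH, rt) would give (2E)-1-[3-(4-bromophenoxy)-2-hydroxy-4,6-dimethoxyphenyl]-3-(4-methoxyphenyl)prop-2-en-1-one F4. Oxidative cyclisation of this chalcone (cat. I2, DMSO, 120 °C) would give 12.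

Step 3 may suffer from slow copper-mediated C–O bond formation at the doubly ortho-substituted phenol, with oxidation of the electron-rich phenol and protodeboronation of the boronic acid consuming the partners. The fallback sets out from 4 and comes back at 6. It replaces the oxidative copper coupling by metal-free arylation with an iodine(III) aryl donor: bis(4-bromophenyl)iodonium triflate, t-BuOK, THF, rt. This ligand coupling is well suited to hindered phenoxides and makes no new compound (F0).

Further compounds

F1 | step 10 | {4-[5,7-dimethoxy-2-(4-methoxyphenyl)-4-oxo-4H-chromen-8-yl]oxyphenyl}boronic acid | COc1ccc(-c2cc(=O)c3c(OC)cc(OC)c(Oc4ccc(B(O)O)cc4)c3o2)cc1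
F2 | step 10 | 8-{4-[(2RS)-5,7-bis(benzyloxy)-4-oxo-3,4-dihydro-2H-chromen-2-yl]phenoxy}-5,7-dimethoxy-2-(4-methoxyphenyl)-4H-chromen-4-one (racemate) | COc1ccc(-c2cc(=O)c3c(OC)cc(OC)c(Oc4ccc(C5CC(=O)c6c(OCc7ccccc7)cc(OCc8ccccc8)cc6O5)cc4)c3o2)cc1
F3 | step 7 | 1-[3-(4-bromophenoxy)-2-hydroxy-4,6-dimethoxyphenyl]ethan-1-one | CC(=O)c1c(OC)cc(OC)c(Oc2ccc(Br)cc2)c1O
F4 | step 7 | (2E)-1-[3-(4-bromophenoxy)-2-hydroxy-4,6-dimethoxyphenyl]-3-(4-methoxyphenyl)prop-2-en-1-one | COc1ccc(/C=C/C(=O)c2c(OC)cc(OC)c(Oc3ccc(Br)cc3)c2O)cc1
F0 | step 3 | none | none
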